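The route rests on forming the bridged nine-membered ring B by ring expansion and not by cyclisation. The key step is an α-ketol shift in a fused 5-8-5 hydroxy-dione: vinylic C1 moves from the C11 carbinol to the neighbouring C12 carbonyl, which in one operation forms C1–C12, enlarges the eight-membered ring to the nine-membered one and sets C12. It exploits the tertiary ketol carbon C12 of ring C, which carries C1 of ring B and lies next to C11. The precursor, a C11-hydroxy-12,13-dione with a C10=C14 alkene, is built from a limonene-derived ring A, a silyloxycyclopentenone ring C, a Suzuki union at C9–C10 and ring-closing metathesis at C1=C2.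

Key step: step 22

Remark: locants C1–C16 are those of the target (ring A = C2–C6, C1 vinylic CH, C7–C9 chain, ring C = C10–C14, C16 = CH2OMe carbon); compound 1 is used as the commercial cis/trans epoxide mixture derived from (R)-(+)-limonene (the epimers converge in step 4), and the (S)-enantiomer of 16 is assumed to be commercially available.

Step 1
Reactants: 1 (4R)-limonene 1,2-oxide
Product: 2 (4R)-p-mentha-1(7),8-dien-2-ol (both C2 epimers)
Conditions: LiN(i-Pr)2, Et2O, 0 °C to reflux
Reagents that add atoms: none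
Why: Lithium amide-induced isomerisation of a trisubstituted epoxide to an allylic alcohol (syn β-elimination) takes the proton from the unhindered methyl group on the epoxide, which gives the exocyclic alkene; the limonene stereocentre, the later C6, is not touched.

Step 2
Reactants: 2 (4R)-p-mentha-1(7),8-dien-2-ol
Product: 3 (6R)-6-(prop-1-en-2-yl)-1-oxaspiro[2.5]octan-4-ol (epoxide oxygen syn to the hydroxyl)
Conditions: VO(acac)2 (2 mol %), t-BuOOH, toluene, 0 °C to rt
Reagents that add atoms: tert-butyl hydroperoxide, CC(C)(C)OO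
Why: Hydroxyl-directed vanadium-catalysed epoxidation oxidises only the alkene of the allylic alcohol and leaves the isopropenyl group; the new centres disappear in step 4.

Step 3
Reactants: 3 (6R)-6-(prop-1-en-2-yl)-1-oxaspiro[2.5]octan-4-ol
Product: 4 (4R)-1-(methoxymethyl)-4-(prop-1-en-2-yl)cyclohexane-1,2-diol
Conditions: NaOMe (0.5 equiv), MeOH, reflux
Reagents that add atoms: methanol, CO
Why: Methoxide opens the spiro-epoxide by SN2 attack at its unhindered CH2 terminus, which installs the C16 methyl ether and leaves a vicinal tertiary/secondary diol.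

Step 4
Reactants: 4 (4R)-1-(methoxymethyl)-4-(prop-1-en-2-yl)cyclohexane-1,2-diol
Product: 5 (3R)-7-methoxy-6-oxo-3-(prop-1-en-2-yl)heptanal
Conditions: NaIO4, THF/H2O, rt
Reagents that add atoms: none
Why: Periodate glycol cleavage breaks the diol C–C bond to the methoxymethyl ketone and the aldehyde, so that all diol diastereomers converge on one compound.

Step 5
Reactants: 5 (3R)-7-methoxy-6-oxo-3-(prop-1-en-2-yl)heptanal
Product: 6 (5S)-2-(methoxymethyl)-5-(prop-1-en-2-yl)cyclopent-1-ene-1-carbaldehyde
Conditions: piperidine (0.2 equiv), AcOH (0.2 equiv), toluene, 60 °C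
Reagents that add atoms: none
Why: Amine-catalysed intramolecular aldol condensation (enamine of the aldehyde onto the activated α-alkoxy ketone, five-membered ring, then loss of water) gives the cyclopentene carbaldehyde, the course established for the parent limonene keto aldehyde.

Step 6
Reactants: 6 (5S)-2-(methoxymethyl)-5-(prop-1-en-2-yl)cyclopent-1-ene-1-carbaldehyde
Product: 7 5-(methoxymethyl)-2-(prop-1-en-2-yl)-6-oxabicyclo[3.1.0]hexane-1-carbaldehyde (C2,C3-epoxide, oxygen trans to the isopropenyl group)
Conditions: H2O2 (30 %), NaOH (0.2 equiv), MeOH, 0 °C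
Reagents that add atoms: hydrogen peroxide, OO
Why: Weitz–Scheffer nucleophilic epoxidation: hydroperoxide adds to C3 of the enal on the ring face away from the isopropenyl group at C6 and the enolate closes the oxirane, which sets the C3–O bond trans to C7 as the target requires.

Step 7
Reactants: 7 2,3-epoxy aldehyde
Product: 8 (1R,3S)-1-(methoxymethyl)-2-methylidene-3-(prop-1-en-2-yl)cyclopentan-1-ol
Conditions: N2H4·H2O, AcOH (cat.), MeOH, 0 °C to rt
Reagents that add atoms: none
Why: Wharton transposition: the hydrazone opens the oxirane at C2 to an alkenyl diazene that loses N2, leaving the C3 oxygen as the tertiary allylic alcohol (configuration from step 6) and the aldehyde carbon as an exocyclic methylene.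

Step 8
Reactants: 8 (1R,3S)-1-(methoxymethyl)-2-methylidene-3-(prop-1-en-2-yl)cyclopentan-1-ol
Product: 10 (2R)-2-[(1S,3R)-3-hydroxy-3-(methoxymethyl)-2-methylidenecyclopentyl]propan-1-ol, via B-alkyl-9-BBN adduct 9 (not isolated)
Conditions: 9-BBN, THF, 0 °C to rt; then NaOH, H2O2, 0 °C
Reagents that add atoms: hydrogen peroxide, OO
Why: Anti-Markovnikov hydroboration–oxidation with the bulky borane takes the isopropenyl group, not the ring methylene flanked by the quaternary C3, and sets C7 by 1,2-induction (allylic C6–H eclipsing the alkene, boron entering on the side away from the substituted C2 flank of ring A).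

Step 9
Reactants: 10 (2R)-2-[(1S,3R)-3-hydroxy-3-(methoxymethyl)-2-methylidenecyclopentyl]propan-1-ol
Product: 11 (2R)-2-[(1S,3R)-3-hydroxy-3-(methoxymethyl)-2-methylidenecyclopentyl]propanal
Conditions: Dess–Martin periodinane, NaHCO3, CH2Cl2, 0 °C
Reagents that add atoms: none
Why: Buffered Dess–Martin oxidation of the primary alcohol leaves the tertiary allylic alcohol untouched and does not epimerise C7.

Step 10
Reactants: 11 (2R)-2-[(1S,3R)-3-hydroxy-3-(methoxymethyl)-2-methylidenecyclopentyl]propanal
Product: 12 (3R)-3-[(1S,3R)-3-hydroxy-3-(methoxymethyl)-2-methylidenecyclopentyl]butan-2-ol (both carbinol epimers)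
Conditions: MeMgBr (2.5 equiv), THF, −78 °C
Reagents that add atoms: methylmagnesium bromide, C[Mg]Br
Why: Grignard addition to the aldehyde brings in C9; the carbinol centre formed is removed in step 11.

Step 11
Reactants: 12 (3R)-3-[(1S,3R)-3-hydroxy-3-(methoxymethyl)-2-methylidenecyclopentyl]butan-2-ol
Product: 13 (3R)-3-[(1S,3R)-3-hydroxy-3-(methoxymethyl)-2-methylidenecyclopentyl]butan-2-one
Conditions: Dess–Martin periodinane, NaHCO3, CH2Cl2, 0 °C
Reagents that add atoms: none
Why: Dess–Martin oxidation of the secondary alcohol gives the C8 methyl ketone under conditions that do not enolise C7.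

Step 12
Reactants: 13 (3R)-3-[(1S,3R)-3-hydroxy-3-(methoxymethyl)-2-methylidenecyclopentyl]butan-2-one
Product: 15 (1R,3S)-1-(methoxymethyl)-2-methylidene-3-[(2R)-3-(triisopropylsilyloxy)but-3-en-2-yl]cyclopentan-1-ol, via dilithium enolate-alkoxide 14 (not isolated)
Conditions: LiN(i-Pr)2 (2.2 equiv), THF, −78 °C; then (i-Pr)3SiOTf (1.1 equiv), −78 °C
Reagents that add atoms: triisopropylsilyl trifluoromethanesulfonate, CC(C)[Si](C(C)C)(C(C)C)OS(=O)(=O)C(F)(F)F
Why: Kinetic deprotonation of the C9 methyl group rather than the hindered C7 methine and O-silylation of the enolate give the 2-silyloxy-1-alkene; the tertiary lithium alkoxide at C3, next to a quaternary carbon, should not take up the bulky silyl triflate at −78 °C.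

Step 13
Reactants: 16 (4S)-4-(tert-butyldimethylsilyloxy)cyclopent-2-en-1-one
Product: 17 (3S,4S)-4-(tert-butyldimethylsilyloxy)-3-(propan-2-yl)-1-(trimethylsilyloxy)cyclopent-1-ene (3,4-trans)
Conditions: i-PrMgCl, CuBr·SMe2 (10 mol %), Me3SiCl, THF, −78 °C
Reagents that add atoms: isopropylmagnesium chloride, CC(C)[Mg]Cl; chlorotrimethylsilane, C[Si](C)(C)Cl
Why: Copper-catalysed conjugate addition places the isopropyl group on C14 trans to the silyloxy group, and Me3SiCl traps the enolate as its silyl enol ether before it can expel the β-silyloxy group.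

Step 14
Reactants: 17 (3S,4S)-4-(tert-butyldimethylsilyloxy)-3-(propan-2-yl)-1-(trimethylsilyloxy)cyclopent-1-ene
Product: 18 (4S)-4-(tert-butyldimethylsilyloxy)-3-(propan-2-yl)cyclopent-2-en-1-one
Conditions: Pd(OAc)2 (10 mol %), O2 (1 atm), DMSO, rt
Reagents that add atoms: none
Why: Saegusa–Ito oxidation (palladium enolate, β-hydride elimination, reoxidation of palladium by O2) restores the enone and removes the C14 centre.

Step 15
Reactants: 18 (4S)-4-(tert-butyldimethylsilyloxy)-3-(propan-2-yl)cyclopent-2-en-1-one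
Product: 20 (4S)-2-bromo-4-(tert-butyldimethylsilyloxy)-3-(propan-2-yl)cyclopent-2-en-1-one, via vicinal dibromide 19 (not isolated)
Conditions: Br2, CH2Cl2, −78 °C; then Et3N, 0 °C
Reagents that add atoms: bromine, BrBr
Why: Addition of bromine to the enone and dehydrobromination of the dibromide through the acidic α-hydrogen give the 2-bromoenone, the usual route for β-substituted enones.

Step 16
Reactants: 15 ring A silyl enol ether; 20 (4S)-2-bromo-4-(tert-butyldimethylsilyloxy)-3-(propan-2-yl)cyclopent-2-en-1-one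
Product: 22 seco enone (ring A carbinol joined through C7(R)-methyl, C8(S)-OSi(i-Pr)3 and C9H2 to C10 of the (13S)-13-silyloxy-14-isopropylcyclopentenone with the ketone at C11), via B-alkyl-9-BBN adduct 21 (not isolated)
Conditions: 9-BBN, THF, 0 °C to rt; then 20, Pd(OAc)2 (5 mol %), SPhos (10 mol %), K3PO4, THF/H2O, 40 °C
Reagents that add atoms: none
Why: 9-BBN adds to the electron-rich silyl enol ether with boron at C9 and hydrogen at C8, the hydride entering anti to ring A on the conformer with C7–H eclipsing the alkene (1,2-anti induction, which gives the C8 configuration of the target), and the B-alkyl Suzuki–Miyaura coupling with the 2-haloenone, for which both partner classes (β-alkoxyalkyl boranes and 2-halo-4-silyloxycyclopentenones) are known, forms C9–C10.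

Step 17
Reactants: 22 seco enone
Product: 23 seco vinyl carbinol (C11 tertiary alcohol carrying the vinyl group trans to the C13 silyloxy group; 11S,13S)
Conditions: CH2=CHMgBr (3 equiv), LaCl3·2LiCl (30 mol %), THF, −78 to 0 °C
Reagents that add atoms: vinylmagnesium bromide, C=C[Mg]Br
Why: Lanthanum-promoted 1,2-addition of the vinyl Grignard reagent to the cyclopentenone carbonyl C11 from the face opposite the C13 silyloxy group sets the C11 carbinol, the lanthanum salt suppressing enolisation towards C12 and loss of the β-silyloxy group.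

Step 18
Reactants: 23 seco vinyl carbinol
Product: 24 fused 5-8-5 carbinol (C11-OH, C13-OSiMe2t-Bu, C8-OSi(i-Pr)3, C3-OH, C1=C2 cis within ring B)
Conditions: second-generation Hoveyda–Grubbs catalyst (10 mol %), toluene (2 mM), 90 °C
Reagents that add atoms: none
Why: Ring-closing olefin metathesis: the ruthenium alkylidene forms at the vinyl group and closes onto the ring A methylene with loss of ethylene, which gives the eight-membered ring B with the C1=C2 bond necessarily cis within the ring (C11 cis to C6); trisubstituted cyclooctenes in fused systems have been closed in this way.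

Step 19
Reactants: 24 fused 5-8-5 carbinol
Product: 25 fused 5-8-5 C11,C13-diol (C8-OSi(i-Pr)3 kept)
Conditions: HF·pyridine, pyridine, THF, 0 °C
Reagents that add atoms: none
Why: Buffered HF·pyridine removes the less hindered allylic tert-butyldimethylsilyl ether at C13 and leaves the triisopropylsilyl ether at C8.

Step 20
Reactants: 25 fused 5-8-5 C11,C13-diol
Product: 26 fused 5-8-5 C11-hydroxy-C13-enone
Conditions: Dess–Martin periodinane, NaHCO3, CH2Cl2, 0 °C
Reagents that add atoms: none
Why: Dess–Martin oxidation of the only secondary alcohol gives the enone conjugated with C10=C14; the two tertiary alcohols cannot be oxidised.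

Step 21
Reactants: 26 fused 5-8-5 C11-hydroxy-C13-enone
Product: 27 fused 5-8-5 C11-hydroxy-12,13-dione (C8 triisopropylsilyl ether)
Conditions: SeO2 (1.5 equiv), 1,4-dioxane, H2O (trace), 80 °C
Reagents that add atoms: selenium dioxide, O=[Se]=O
Why: Riley oxidation: SeO2 reacts through the enol towards C12, the only α-CH2 of the ketone, and because C11 carries no hydrogen the α-seleno intermediate cannot eliminate to a dienone and collapses to the 12,13-dione.

Step 22
Reactants: 27 fused 5-8-5 C11-hydroxy-12,13-dione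
Product: 28 bridged 5-9-5 C12-hydroxy-11,13-dione (C8 triisopropylsilyl ether)
Conditions: Al(Ot-Bu)3 (0.3 equiv), toluene, 60 °C
Reagents that add atoms: none
Why: Aluminium exchanges onto the C11 hydroxyl and binds the C12 carbonyl, and the C11 alkoxide then pushes the C1–C11 σ-bond onto C12, so that C1–C12 forms as C1–C11 breaks, C11 becomes a ketone and the former C12 carbonyl oxygen becomes the tertiary hydroxyl. The closest known reaction type is the α-ketol (acyloin) rearrangement used as a ring-expanding 1,2-shift, as in the D-homoannulation of 17-hydroxy-20-keto steroids. The nine-membered ring B is not closed by a cyclisation but arises by ring expansion, C12 being inserted between C1 and C11 of the eight-membered ring while ring C stays five-membered and becomes the one- and two-atom bridges. The new stereocentre C12 is fixed by the suprafacial course of the shift: C1 leaves C11 and arrives at C12 on the same face of ring C, so the C11 configuration set in step 17 is relayed to C12 and the hydroxyl ends on the opposite face. The step needs C1 and not the ring bond C10–C11 to migrate and needs the equilibrium to lie on the product side; the first is secured because a shift of C10 would contract ring C to a cyclobutenone, the second because a vicinal dione conjugated on one side only is exchanged for an ene-1,3-dione in which both the C11 and the C13 carbonyl are conjugated with C10=C14. A non-nucleophilic aluminium alkoxide is chosen so that no benzilic-acid contraction of the 1,2-dione competes.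

Step 23
Reactants: 28 bridged 5-9-5 C12-hydroxy-11,13-dione
Product: 29 8-O-triisopropylsilyl brassicicene M
Conditions: MeMgBr (5 equiv), THF, −78 °C
Reagents that add atoms: methylmagnesium bromide, C[Mg]Br
Why: The Grignard reagent adds to the C11 carbonyl, which is less hindered than the C13 carbonyl flanked by the isopropyl-bearing C14, and from the face of ring C opposite the C1 bridge, which sets C11 with the methyl group cis to the C12 hydroxyl.

Step 24
Reactants: 29 8-O-triisopropylsilyl brassicicene M
Product: 30 brassicicene M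
Conditions: HF·pyridine, THF, 0 °C to rt
Reagents that add atoms: none
Why: Fluoride cleavage of the C8 silyl ether under mildly acidic conditions, which avoid base-induced shifts of the α-ketol.

Compound list

1 | (4R)-limonene 1,2-oxide (cis/trans mixture) | CC1(O2)CC[C@H](CC12)C(C)=C | starting material
2 | (4R)-p-mentha-1(7),8-dien-2-ol (C2 epimers) | C=C1CC[C@H](CC1O)C(C)=C | intermediate
3 | (6R)-6-(prop-1-en-2-yl)-1-oxaspiro[2.5]octan-4-ol | O1CC12CC[C@H](CC2O)C(C)=C | intermediate
4 | (4R)-1-(methoxymethyl)-4-(prop-1-en-2-yl)cyclohexane-1,2-diol | COCC1(O)CC[C@H](CC1O)C(C)=C | intermediate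
5 | (3R)-7-methoxy-6-oxo-3-(prop-1-en-2-yl)heptanal | COCC(=O)CC[C@H](CC=O)C(C)=C | intermediate
6 | (5S)-2-(methoxymethyl)-5-(prop-1-en-2-yl)cyclopent-1-ene-1-carbaldehyde | COCC1=C(C=O)[C@@H](CC1)C(C)=C | intermediate
7 | 5-(methoxymethyl)-2-(prop-1-en-2-yl)-6-oxabicyclo[3.1.0]hexane-1-carbaldehyde, epoxide oxygen trans to isopropenyl | COC[C@@]1(O2)CC[C@@H](C(C)=C)[C@@]12C=O | intermediate
8 | (1R,3S)-1-(methoxymethyl)-2-methylidene-3-(prop-1-en-2-yl)cyclopentan-1-ol | COC[C@@]1(O)CC[C@@H](C(C)=C)C1=C | intermediate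
9 | B-alkyl-9-BBN adduct of 8 (boron at C8) | COC[C@@]1(O)CC[C@@H]([C@@H](C)CB2C3CCCC2CCC3)C1=C | intermediate (not isolated)
10 | (2R)-2-[(1S,3R)-3-hydroxy-3-(methoxymethyl)-2-methylidenecyclopentyl]propan-1-ol | COC[C@@]1(O)CC[C@@H]([C@@H](C)CO)C1=C | intermediate
11 | (2R)-2-[(1S,3R)-3-hydroxy-3-(methoxymethyl)-2-methylidenecyclopentyl]propanal | COC[C@@]1(O)CC[C@@H]([C@@H](C)C=O)C1=C | intermediate
12 | (3R)-3-[(1S,3R)-3-hydroxy-3-(methoxymethyl)-2-methylidenecyclopentyl]butan-2-ol (carbinol epimers) | COC[C@@]1(O)CC[C@@H]([C@@H](C)C(C)O)C1=C | intermediate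
13 | (3R)-3-[(1S,3R)-3-hydroxy-3-(methoxymethyl)-2-methylidenecyclopentyl]butan-2-one | COC[C@@]1(O)CC[C@@H]([C@@H](C)C(C)=O)C1=C | intermediate
14 | dilithium salt of 13 (C3 alkoxide, C8=C9 enolate) | [Li+].[Li+].COC[C@@]1([O-])CC[C@@H]([C@@H](C)C(=C)[O-])C1=C | intermediate (not isolated)
15 | (1R,3S)-1-(methoxymethyl)-2-methylidene-3-[(2R)-3-(triisopropylsilyloxy)but-3-en-2-yl]cyclopentan-1-ol | COC[C@@]1(O)CC[C@@H]([C@@H](C)C(=C)O[Si](C(C)C)(C(C)C)C(C)C)C1=C | intermediate
16 | (4S)-4-(tert-butyldimethylsilyloxy)cyclopent-2-en-1-one | O=C1C=C[C@@H](O[Si](C)(C)C(C)(C)C)C1 | starting material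
17 | (3S,4S)-4-(tert-butyldimethylsilyloxy)-3-(propan-2-yl)-1-(trimethylsilyloxy)cyclopent-1-ene | C[Si](C)(C)OC1=C[C@H](C(C)C)[C@@H](O[Si](C)(C)C(C)(C)C)C1 | intermediate
18 | (4S)-4-(tert-butyldimethylsilyloxy)-3-(propan-2-yl)cyclopent-2-en-1-one | O=C1C=C(C(C)C)[C@@H](O[Si](C)(C)C(C)(C)C)C1 | intermediate
19 | (4S)-2,3-dibromo-4-(tert-butyldimethylsilyloxy)-3-(propan-2-yl)cyclopentan-1-one | O=C1C(Br)C(Br)(C(C)C)[C@@H](O[Si](C)(C)C(C)(C)C)C1 | intermediate (not isolated)
20 | (4S)-2-bromo-4-(tert-butyldimethylsilyloxy)-3-(propan-2-yl)cyclopent-2-en-1-one | O=C1C(Br)=C(C(C)C)[C@@H](O[Si](C)(C)C(C)(C)C)C1 | intermediate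
21 | B-alkyl-9-BBN adduct of 15 (boron at C9, 8S silyl ether) | COC[C@@]1(O)CC[C@@H]([C@@H](C)[C@@H](O[Si](C(C)C)(C(C)C)C(C)C)CB2C3CCCC2CCC3)C1=C | intermediate (not isolated)
22 | seco enone (3R,6S,7R,8S,13S): ring A methylidene carbinol, C8 triisopropylsilyl ether, C9 on C10 of the 13-silyloxy-14-isopropylcyclopent-10(14)-en-11-one | COC[C@@]1(O)CC[C@@H]([C@@H](C)[C@@H](O[Si](C(C)C)(C(C)C)C(C)C)CC2=C(C(C)C)[C@@H](O[Si](C)(C)C(C)(C)C)CC2=O)C1=C | intermediate
23 | seco vinyl carbinol (3R,6S,7R,8S,11S,13S): as 22 with C11 C(OH)(CH=CH2), vinyl trans to the C13 silyloxy group | COC[C@@]1(O)CC[C@@H]([C@@H](C)[C@@H](O[Si](C(C)C)(C(C)C)C(C)C)CC2=C(C(C)C)[C@@H](O[Si](C)(C)C(C)(C)C)C[C@]2(O)C=C)C1=C | intermediate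
24 | fused 5-8-5 carbinol: C3-OH, C11-OH, C13-OSiMe2t-Bu, C8-OSi(i-Pr)3, C1=C2 and C10=C14 alkenes | COC[C@@]1(O)CC[C@@H]2/C1=C\[C@@]3(O)C[C@H](O[Si](C)(C)C(C)(C)C)C(C(C)C)=C3C[C@H](O[Si](C(C)C)(C(C)C)C(C)C)[C@@H]2C | intermediate
25 | fused 5-8-5 C3,C11,C13-triol C8 triisopropylsilyl ether | COC[C@@]1(O)CC[C@@H]2/C1=C\[C@@]3(O)C[C@H](O)C(C(C)C)=C3C[C@H](O[Si](C(C)C)(C(C)C)C(C)C)[C@@H]2C | intermediate
26 | fused 5-8-5 C11-hydroxy-C13-enone (C12 CH2) | COC[C@@]1(O)CC[C@@H]2/C1=C\[C@@]3(O)CC(=O)C(C(C)C)=C3C[C@H](O[Si](C(C)C)(C(C)C)C(C)C)[C@@H]2C | intermediate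
27 | fused 5-8-5 C11-hydroxy-12,13-dione, C8 triisopropylsilyl ether (key-step precursor) | COC[C@@]1(O)CC[C@@H]2/C1=C\[C@@]3(O)C(=O)C(=O)C(C(C)C)=C3C[C@H](O[Si](C(C)C)(C(C)C)C(C)C)[C@@H]2C | intermediate
28 | bridged 5-9-5 C12-hydroxy-11,13-dione, C8 triisopropylsilyl ether (key-step product) | COC[C@@]1(O)CC[C@@H]2/C1=C\[C@@]1(O)C(=O)C(C(C)C)=C(C[C@H](O[Si](C(C)C)(C(C)C)C(C)C)[C@@H]2C)C1=O | intermediate
29 | 8-O-triisopropylsilyl brassicicene M | COC[C@@]1(O)CC[C@@H]2/C1=C\[C@@]1(O)C(=O)C(C(C)C)=C(C[C@H](O[Si](C(C)C)(C(C)C)C(C)C)[C@@H]2C)[C@@]1(C)O | intermediate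
30 | brassicicene M | COC[C@@]1(O)CC[C@@H]2/C1=C\[C@@]1(O)C(=O)C(C(C)C)=C(C[C@H](O)[C@@H]2C)[C@@]1(C)O | target

Total step count: 24. Longest linear sequence: 21 steps (steps 1–12 and 16–24); steps 13–15 prepare the ring C fragment.

Steps most likely to fail

Step 18 (ring-closing metathesis). The ruthenium alkylidene formed at the vinyl group may fail to engage the hindered 1,1-disubstituted alkene of ring A, so that dimerisation through the vinyl group outruns closure of the eight-membered ring. The fallback sets out from 22 and returns at 24, and replaces metathesis by addition of an alkenyl metal to the C11 ketone. The ring A methylene of 22 is hydroborated with catecholborane and RhCl(PPh3)3, which spares the enone carbonyl, and oxidised with NaBO3 to the C1 primary alcohol F1. Dess–Martin oxidation gives the C1 aldehyde F2 and hydrazine the C1 hydrazone F3. Iodine with tetramethylguanidine (Barton vinyl iodide synthesis) then gives the C1 alkenyl iodide F4, in which iodine should stand mainly cis to the less hindered C6. CrCl2 with catalytic NiCl2 in DMSO (Nozaki–Hiyama–Kishi reaction) finally adds C1 to the C11 ketone from the face opposite the C13 silyloxy group and closes ring B to 24.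

Step 22 (α-ketol shift). The shift may stall because the bridged product is more strained than the conjugation gain can pay for, or the C11 alkoxide may open ring C by retro-aldol-type cleavage instead of migrating C1. The fallback sets out from 23 and returns at 28, and moves the shift to the monocyclic stage, where no strain is built up. Compound 23 is desilylated at C13 with HF·pyridine to the seco C13 alcohol F5 and oxidised with Dess–Martin periodinane to the seco C13 enone F6. SeO2 then gives the seco 11-hydroxy-11-vinyl-12,13-dione F7. Al(Ot-Bu)3 shifts the vinyl group from C11 to C12 to give the seco 12-hydroxy-12-vinyl-11,13-dione F8. Ring-closing metathesis between this vinyl group and the ring A methylene (second-generation Hoveyda–Grubbs catalyst) then closes the nine-membered ring directly to 28.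

Step 21 (SeO2 oxidation). Hot selenous acid may oxidise allylic positions (C9, C6) or ionise the tertiary allylic hydroxyls before the C12 methylene is oxidised. The fallback sets out from 26 and returns at 27. Compound 26 is deprotonated with LiN(SiMe3)2 (excess, THF, −78 °C; kinetic C12 enolate) and hydroxylated with 2-(phenylsulfonyl)-3-phenyloxaziridine to the C12 hydroxy ketone F9, which Dess–Martin periodinane oxidises to 27.

Further compounds

F1 | step 18 | C1 primary alcohol from hydroboration of the ring A methylene of 22 (C2 epimers) | COC[C@@]1(O)CC[C@@H]([C@@H](C)[C@@H](O[Si](C(C)C)(C(C)C)C(C)C)CC2=C(C(C)C)[C@@H](O[Si](C)(C)C(C)(C)C)CC2=O)C1CO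
F2 | step 18 | C1 aldehyde | COC[C@@]1(O)CC[C@@H]([C@@H](C)[C@@H](O[Si](C(C)C)(C(C)C)C(C)C)CC2=C(C(C)C)[C@@H](O[Si](C)(C)C(C)(C)C)CC2=O)C1C=O
F3 | step 18 | C1 hydrazone | COC[C@@]1(O)CC[C@@H]([C@@H](C)[C@@H](O[Si](C(C)C)(C(C)C)C(C)C)CC2=C(C(C)C)[C@@H](O[Si](C)(C)C(C)(C)C)CC2=O)C1C=NN
F4 | step 18 | C1 alkenyl iodide (iodine cis to C6) | COC[C@@]1(O)CC[C@@H]([C@@H](C)[C@@H](O[Si](C(C)C)(C(C)C)C(C)C)CC2=C(C(C)C)[C@@H](O[Si](C)(C)C(C)(C)C)CC2=O)/C1=C\I
F5 | step 22 | seco C13 alcohol (C11 vinyl carbinol, C13-OH) | COC[C@@]1(O)CC[C@@H]([C@@H](C)[C@@H](O[Si](C(C)C)(C(C)C)C(C)C)CC2=C(C(C)C)[C@@H](O)C[C@]2(O)C=C)C1=C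
F6 | step 22 | seco C13 enone | COC[C@@]1(O)CC[C@@H]([C@@H](C)[C@@H](O[Si](C(C)C)(C(C)C)C(C)C)CC2=C(C(C)C)C(=O)C[C@]2(O)C=C)C1=C
F7 | step 22 | seco 11-hydroxy-11-vinyl-12,13-dione | COC[C@@]1(O)CC[C@@H]([C@@H](C)[C@@H](O[Si](C(C)C)(C(C)C)C(C)C)CC2=C(C(C)C)C(=O)C(=O)[C@]2(O)C=C)C1=C
F8 | step 22 | seco 12-hydroxy-12-vinyl-11,13-dione | COC[C@@]1(O)CC[C@@H]([C@@H](C)[C@@H](O[Si](C(C)C)(C(C)C)C(C)C)CC2=C(C(C)C)C(=O)[C@](O)(C=C)C2=O)C1=C
F9 | step 21 | C12 hydroxy ketone of 26 (C12 epimers) | COC[C@@]1(O)CC[C@@H]2/C1=C\[C@@]3(O)C(O)C(=O)C(C(C)C)=C3C[C@H](O[Si](C(C)C)(C(C)C)C(C)C)[C@@H]2C
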